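**Strategy.** The side chain is cut between C7, the β-carbon of the C7=C8–C9(=O) enone, and the bis-allylic stereocentre C6 (chain numbered from the pyranone-bound C2). A nickel-catalysed, ligand-controlled Markovnikov hydroalkenylation joins an achiral hydroxypyranone triene to a β-boryl dienone. In one operation it forms C6–C7, turns the terminal CH2 into the C6 methyl group and sets 6S, delivering the target without protecting groups. It exploits the skipped C4=C5/C7=C8 diene: C6 is the free terminus of an allyl unit whose other terminus C4 is methyl-blocked and conjugated through C2=C3 to the pyranone ring. The boryl dienone comes from (S)-2-methylbutanol, which supplies 12S.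

Key step: step 11

Assumption: alcohols 5 and 7 are carried as mixtures of C3 epimers, because this carbon becomes the C9 ketone in step 5. Side-chain locants in the text follow the tetradeca-2,4,7,10-tetraen-2-yl numbering of the target name.

Step 1
Reactants: 1 (S)-2-methylbutan-1-ol
Product: 2 (S)-2-methylbutanal
Conditions: TEMPO (1 mol %), NaOCl, KBr (10 mol %), NaHCO3, CH2Cl2/H2O, 0 °C; used as a dried CH2Cl2 solution
Reagents that add atoms: none
Why: The TEMPO/hypochlorite (Anelli) oxidation of a primary alcohol stops at the aldehyde and, being fast, cold and buffered, should leave the α-stereocentre untouched.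

Step 2
Reactants: 2 (S)-2-methylbutanal; 3 2-(triphenylphosphoranylidene)propanal
Product: 4 (2E,4S)-2,4-dimethylhex-2-enal
Conditions: toluene, 80 °C (sealed)
Reagents that add atoms: none
Why: Wittig olefination with the formyl-stabilised ylide should give the E-trisubstituted enal, and the aliphatic aldehyde is expected to react well before the less electrophilic enal product.

Step 3
Reactants: 4 (2E,4S)-2,4-dimethylhex-2-enal
Product: 5 (4E,6S)-4,6-dimethyloct-4-en-1-yn-3-ol (C3 epimers)
Conditions: ethynylmagnesium bromide (1.3 equiv), THF, −78 → 0 °C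
Reagents that add atoms: ethynylmagnesium bromide, C#C[Mg]Br
Why: Grignard 1,2-addition to the α-branched enal gives the propargylic alcohol; the new carbinol centre forms without control and is removed by oxidation in step 5.

Step 4
Reactants: 5 (4E,6S)-4,6-dimethyloct-4-en-1-yn-3-ol
Product: 7 (1E,4E,6S)-2,4,6-trimethyl-1-(4,4,5,5-tetramethyl-1,3,2-dioxaborolan-2-yl)octa-1,4-dien-3-ol (C3 epimers), via alkenyl dimethylalane 6 (not isolated)
Conditions: AlMe3 (3.5 equiv), Cp2ZrCl2 (25 mol %), CH2Cl2, 0 °C → rt; then MeOBpin (4 equiv), 0 °C → rt; aq. KNaC4H4O6 work-up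
Reagents that add atoms: trimethylaluminium, C[Al](C)C; 2-methoxy-4,4,5,5-tetramethyl-1,3,2-dioxaborolane (MeOBpin), COB1OC(C)(C)C(C)(C)O1
Why: Zirconium-catalysed Negishi carboalumination adds methyl and aluminium syn across the terminal alkyne with methyl on the internal carbon, so that aluminium, and after aluminium-to-boron exchange the boron, should stand trans to the carbinol carbon (1E).

Step 5
Reactants: 7 (1E,4E,6S)-2,4,6-trimethyl-1-(4,4,5,5-tetramethyl-1,3,2-dioxaborolan-2-yl)octa-1,4-dien-3-ol
Product: 8 (1E,4E,6S)-2,4,6-trimethyl-1-(4,4,5,5-tetramethyl-1,3,2-dioxaborolan-2-yl)octa-1,4-dien-3-one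
Conditions: Dess–Martin periodinane (1.3 equiv), NaHCO3, CH2Cl2, 0 °C → rt
Reagents that add atoms: none
Why: Buffered Dess–Martin oxidation of the bis-allylic alcohol should give the cross-conjugated dienone without touching the alkenyl pinacol boronate or the alkene geometries.

Step 6
Reactants: 9 acrolein; 3 2-(triphenylphosphoranylidene)propanal
Product: 10 (2E)-2-methylpenta-2,4-dienal
Conditions: acrolein (3 equiv), CH2Cl2, 0 °C → rt; volatile, used as a concentrated solution
Reagents that add atoms: none
Why: E-selective Wittig olefination; excess of the more electrophilic acrolein should hold the reaction at the mono-homologated dienal.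

Step 7
Reactants: 10 (2E)-2-methylpenta-2,4-dienal; 3 2-(triphenylphosphoranylidene)propanal
Product: 11 (2E,4E)-2,4-dimethylhepta-2,4,6-trienal
Conditions: toluene, 90 °C, BHT (cat.)
Reagents that add atoms: none
Why: A second Wittig homologation with the same stabilised ylide should add the next E-trisubstituted enal unit, with the radical inhibitor protecting the terminal diene.

Step 8
Reactants: 12 ethyl 2-methyl-3-oxopentanoate; 11 (2E,4E)-2,4-dimethylhepta-2,4,6-trienal
Product: 14 ethyl (6E,8E)-5-hydroxy-2,4,6,8-tetramethyl-3-oxoundeca-6,8,10-trienoate (diastereomer mixture), via ketoester dianion 13 (not isolated)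
Conditions: 12, NaH, THF, 0 °C; n-BuLi, 0 °C; then 11, −78 °C
Reagents that add atoms: none
Why: The β-ketoester dianion reacts at its more basic γ-carbon in an aldol 1,2-addition to the enal; the stereocentres formed are all lost in steps 9 and 10.

Step 9
Reactants: 14 ethyl (6E,8E)-5-hydroxy-2,4,6,8-tetramethyl-3-oxoundeca-6,8,10-trienoate
Product: 15 ethyl (6E,8E)-2,4,6,8-tetramethyl-3,5-dioxoundeca-6,8,10-trienoate
Conditions: Dess–Martin periodinane (1.5 equiv), NaHCO3, CH2Cl2, rt
Reagents that add atoms: none
Why: Dess–Martin oxidation of the allylic β-hydroxy ketone should give the β,δ-diketo ester under neutral conditions that spare the triene.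

Step 10
Reactants: 15 ethyl (6E,8E)-2,4,6,8-tetramethyl-3,5-dioxoundeca-6,8,10-trienoate
Product: 16 4-hydroxy-3,5-dimethyl-6-[(2E,4E)-4-methylhepta-2,4,6-trien-2-yl]-2H-pyran-2-one
Conditions: DBU (1.5 equiv), toluene, 60 °C; work-up at pH 3
Reagents that add atoms: none
Why: Base-mediated enolisation of the C5 ketone and O-acylation by the ester (lactonisation with loss of ethanol), followed by tautomerisation, is the standard route to 4-hydroxy-2-pyranones from β,δ-diketo esters.

Step 11
Reactants: 16 4-hydroxy-3,5-dimethyl-6-[(2E,4E)-4-methylhepta-2,4,6-trien-2-yl]-2H-pyran-2-one; 8 (1E,4E,6S)-2,4,6-trimethyl-1-(4,4,5,5-tetramethyl-1,3,2-dioxaborolan-2-yl)octa-1,4-dien-3-one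
Product: 17 4-hydroxy-3,5-dimethyl-6-[(2E,4E,6S,7E,10E,12S)-4,6,8,10,12-pentamethyl-9-oxotetradeca-2,4,7,10-tetraen-2-yl]-2H-pyran-2-one
Conditions: Ni(cod)2 (10 mol %), DTBM-SEGPHOS (12 mol %; whichever antipode a model coupling shows to give 6S), 8 (1.5 equiv), MeOH/THF 1:1, 40 °C; work-up at pH 4
Reagents that add atoms: none
Why: Proposed new method: zerovalent nickel bound to the chiral bisphosphine should coordinate the terminal diene of 16 (its C4=C5 and C6=C7 bonds) and, with methanol or the acidic pyranone OH as proton donor, give an η3-allyl nickel alkoxide spanning C4–C6 in which the future C6 methyl group is already formed; transfer of the alkenyl group from the pinacol boronate 8 to nickel and C–C reductive elimination at C6 then release 17 and return zerovalent nickel. The closest known reaction types are the nickel-catalysed enantioselective Markovnikov hydroarylation of 1-substituted 1,3-dienes with arylboron reagents in alcohols and the analogous hydroalkenylation of styrenes with alkenylboronic acids; a pyranone-conjugated triene and a β-boryl enone have not been used in them. No ring is closed. The new 6S centre is set by the ligand, which differentiates the two faces of the allyl terminus in the C–C bond-forming event; the remote 12S centre is not expected to bias it, so the ligand antipode is fixed in a model coupling. The step needs the terminal alkene to react in preference to the trisubstituted ones and C6 rather than C4 or C2 to be bonded: C4 and C2 carry methyl groups, so bonding there would build a quaternary centre and break conjugation with the pyranone ring, whereas bonding at C6 keeps the 2E,4E-diene and the syn-allyl geometry preserves 4E. The α-methylated, trisubstituted enone alkenes of 8 and 17 are poor ligands for nickel and the medium is neutral, which should spare the dienone and the base-labile bis-allylic C6–H.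

**Compound list**

1 | (S)-2-methylbutan-1-ol | CC[C@H](C)CO | starting material
2 | (S)-2-methylbutanal | CC[C@H](C)C=O | intermediate
3 | 2-(triphenylphosphoranylidene)propanal | CC(C=O)=P(c1ccccc1)(c1ccccc1)c1ccccc1 | starting material
4 | (2E,4S)-2,4-dimethylhex-2-enal | CC[C@H](C)/C=C(\C)C=O | intermediate
5 | (4E,6S)-4,6-dimethyloct-4-en-1-yn-3-ol (C3 epimers) | CC[C@H](C)/C=C(\C)C(O)C#C | intermediate
6 | dimethyl[(1E,4E,6S)-3-(dimethylalumanyloxy)-2,4,6-trimethylocta-1,4-dien-1-yl]alumane (not isolated) | CC[C@H](C)/C=C(\C)C(O[Al](C)C)/C(C)=C/[Al](C)C | intermediate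
7 | (1E,4E,6S)-2,4,6-trimethyl-1-(4,4,5,5-tetramethyl-1,3,2-dioxaborolan-2-yl)octa-1,4-dien-3-ol (C3 epimers) | CC[C@H](C)/C=C(\C)C(O)/C(C)=C/B1OC(C)(C)C(C)(C)O1 | intermediate
8 | (1E,4E,6S)-2,4,6-trimethyl-1-(4,4,5,5-tetramethyl-1,3,2-dioxaborolan-2-yl)octa-1,4-dien-3-one | CC[C@H](C)/C=C(\C)C(=O)/C(C)=C/B1OC(C)(C)C(C)(C)O1 | intermediate
9 | acrolein | C=CC=O | starting material
10 | (2E)-2-methylpenta-2,4-dienal | C=C/C=C(\C)C=O | intermediate
11 | (2E,4E)-2,4-dimethylhepta-2,4,6-trienal | C=C/C=C(C)/C=C(\C)C=O | intermediate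
12 | ethyl 2-methyl-3-oxopentanoate | CCOC(=O)C(C)C(=O)CC | starting material
13 | sodium lithium dianion (2,4-dienolate) of ethyl 2-methyl-3-oxopentanoate (not isolated) | CCOC([O-])=C(C)C([O-])=CC.[Na+].[Li+] | intermediate
14 | ethyl (6E,8E)-5-hydroxy-2,4,6,8-tetramethyl-3-oxoundeca-6,8,10-trienoate (diastereomer mixture) | CCOC(=O)C(C)C(=O)C(C)C(O)/C(C)=C/C(C)=C/C=C | intermediate
15 | ethyl (6E,8E)-2,4,6,8-tetramethyl-3,5-dioxoundeca-6,8,10-trienoate | CCOC(=O)C(C)C(=O)C(C)C(=O)/C(C)=C/C(C)=C/C=C | intermediate
16 | 4-hydroxy-3,5-dimethyl-6-[(2E,4E)-4-methylhepta-2,4,6-trien-2-yl]-2H-pyran-2-one | C=C/C=C(C)/C=C(\C)c1oc(=O)c(C)c(O)c1C | intermediate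
17 | 4-hydroxy-3,5-dimethyl-6-[(2E,4E,6S,7E,10E,12S)-4,6,8,10,12-pentamethyl-9-oxotetradeca-2,4,7,10-tetraen-2-yl]-2H-pyran-2-one | CC[C@H](C)/C=C(\C)C(=O)/C(C)=C/[C@@H](C)/C=C(C)/C=C(\C)c1oc(=O)c(C)c(O)c1C | target

**Total step count:** 11. **Longest linear sequence:** 6 steps (1–5 and 11; the pyranone branch, steps 6–10 and 11, is equally long).

**Steps most likely to fail**

Step 11 (proposed new method). The catalyst may stall because the acidic pyranone protonates or binds nickel, boron-to-nickel transfer from the electron-poor boronate may be slow and lose out to protodeboronation, or face selectivity at C6 may be poor. The fallback uses known chemistry, a stereoinvertive palladium-catalysed Suzuki–Miyaura coupling of an enantioenriched secondary allylic carbonate; it sets out from ylide 3 (and dianion 13) and comes back to the route at 17. Commercial (R)-2-(tert-butyldimethylsilyloxy)propanal F1 is taken through two Wittig reactions with 3 to (2E,4R)-4-(tert-butyldimethylsilyloxy)-2-methylpent-2-enal F2 and (2E,4E,6R)-6-(tert-butyldimethylsilyloxy)-2,4-dimethylhepta-2,4-dienal F3. Aldol addition of 13 gives ethyl (6E,8E,10R)-10-(tert-butyldimethylsilyloxy)-5-hydroxy-2,4,6,8-tetramethyl-3-oxoundeca-6,8-dienoate F4, Dess–Martin oxidation the 3,5-dioxo ester F5, and DBU lactonisation the silyloxy pyranone F6. HF·pyridine frees the (R)-allylic alcohol F7, and methyl chloroformate/pyridine gives the bis(methyl carbonate) F8. With Pd(PPh3)4, 8 and CsF in THF/H2O at 40 °C, zerovalent palladium should ionise the allylic carbonate with inversion and deliver the alkenyl group from the metal face to the less hindered C6 terminus (net inversion, 6R carbonate to 6S product). This gives the 4-O-methoxycarbonyl derivative of 17, F9, whose labile pyranyl carbonate is cleaved in the same aqueous fluoride medium to return 17.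

Step 4. The doubly activated (allylic and propargylic) aluminium alkoxide may ionise under the Lewis-acidic conditions with methyl transfer to C3, and aluminium-to-boron exchange may be incomplete. The fallback masks the carbinol and replaces carboalumination by copper-catalysed borylcupration; it sets out from 5 and comes back at 7. TBSCl/imidazole gives tert-butyl{[(4E,6S)-4,6-dimethyloct-4-en-1-yn-3-yl]oxy}dimethylsilane F10. Copper-catalysed methylboration (CuCl, Xantphos, B2pin2, MeI, NaOtBu, THF, rt) should add boron to the terminal carbon and copper syn to the internal one, and methyl iodide captures the alkenylcopper with retention to give the silyl ether of 7, F11. HF·pyridine then returns 7.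

Step 7. At the temperature the sluggish α-methyl enal needs, the terminal diene may be lost by Diels–Alder dimerisation or polymerisation. The fallback replaces the hot Wittig by a room-temperature phosphonate olefination and a redox adjustment; it sets out from 10 and comes back at 11. Horner–Wadsworth–Emmons reaction with triethyl 2-phosphonopropionate (NaH, THF, 0 °C) gives ethyl (2E,4E)-2,4-dimethylhepta-2,4,6-trienoate F12, iBu2AlH (CH2Cl2, −78 °C) gives (2E,4E)-2,4-dimethylhepta-2,4,6-trien-1-ol F13, and MnO2 (CH2Cl2, rt) returns 11.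

**Further compounds**

F1 | step 11 | (R)-2-(tert-butyldimethylsilyloxy)propanal | C[C@@H](O[Si](C)(C)C(C)(C)C)C=O
F2 | step 11 | (2E,4R)-4-(tert-butyldimethylsilyloxy)-2-methylpent-2-enal | C[C@@H](O[Si](C)(C)C(C)(C)C)/C=C(\C)C=O
F3 | step 11 | (2E,4E,6R)-6-(tert-butyldimethylsilyloxy)-2,4-dimethylhepta-2,4-dienal | C[C@@H](O[Si](C)(C)C(C)(C)C)/C=C(C)/C=C(\C)C=O
F4 | step 11 | ethyl (6E,8E,10R)-10-(tert-butyldimethylsilyloxy)-5-hydroxy-2,4,6,8-tetramethyl-3-oxoundeca-6,8-dienoate | CCOC(=O)C(C)C(=O)C(C)C(O)/C(C)=C/C(C)=C/[C@@H](C)O[Si](C)(C)C(C)(C)C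
F5 | step 11 | ethyl (6E,8E,10R)-10-(tert-butyldimethylsilyloxy)-2,4,6,8-tetramethyl-3,5-dioxoundeca-6,8-dienoate | CCOC(=O)C(C)C(=O)C(C)C(=O)/C(C)=C/C(C)=C/[C@@H](C)O[Si](C)(C)C(C)(C)C
F6 | step 11 | 6-[(2E,4E,6R)-6-(tert-butyldimethylsilyloxy)-4-methylhepta-2,4-dien-2-yl]-4-hydroxy-3,5-dimethyl-2H-pyran-2-one | C[C@@H](O[Si](C)(C)C(C)(C)C)/C=C(C)/C=C(\C)c1oc(=O)c(C)c(O)c1C
F7 | step 11 | 4-hydroxy-6-[(2E,4E,6R)-6-hydroxy-4-methylhepta-2,4-dien-2-yl]-3,5-dimethyl-2H-pyran-2-one | C[C@@H](O)/C=C(C)/C=C(\C)c1oc(=O)c(C)c(O)c1C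
F8 | step 11 | (2R,3E,5E)-6-[4-(methoxycarbonyloxy)-3,5-dimethyl-2-oxo-2H-pyran-6-yl]-4-methylhepta-3,5-dien-2-yl methyl carbonate | C[C@@H](OC(=O)OC)/C=C(C)/C=C(\C)c1oc(=O)c(C)c(OC(=O)OC)c1C
F9 | step 11 | 4-O-methoxycarbonyl derivative of 17 | CC[C@H](C)/C=C(\C)C(=O)/C(C)=C/[C@@H](C)/C=C(C)/C=C(\C)c1oc(=O)c(C)c(OC(=O)OC)c1C
F10 | step 4 | tert-butyl{[(4E,6S)-4,6-dimethyloct-4-en-1-yn-3-yl]oxy}dimethylsilane | CC[C@H](C)/C=C(\C)C(O[Si](C)(C)C(C)(C)C)C#C
F11 | step 4 | tert-butyldimethyl{[(1E,4E,6S)-2,4,6-trimethyl-1-(4,4,5,5-tetramethyl-1,3,2-dioxaborolan-2-yl)octa-1,4-dien-3-yl]oxy}silane | CC[C@H](C)/C=C(\C)C(O[Si](C)(C)C(C)(C)C)/C(C)=C/B1OC(C)(C)C(C)(C)O1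
F12 | step 7 | ethyl (2E,4E)-2,4-dimethylhepta-2,4,6-trienoate | CCOC(=O)/C(C)=C/C(C)=C/C=C
F13 | step 7 | (2E,4E)-2,4-dimethylhepta-2,4,6-trien-1-ol | OC/C(C)=C/C(C)=C/C=C
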